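All constants are those of an exercise, and the outcome is calculated.

At the reading, 8.0 min into the run, this flask holds whatever target the dissolved gas has caught from a substrate that is meanwhile condensing with itself.

    dissolved gas → decomposed reagent (k1 = 0.0062 s⁻¹)
    gas phase ⇌ dissolved gas, rate k2*(csat - [dissolved gas]) (k2 = 0.0067 s⁻¹, csat = 5.3 mM)
    2 substrate → self-condensation product (k3 = 0.62 M⁻¹ s⁻¹)
    substrate + dissolved gas → target (k4 = 0.42 M⁻¹ s⁻¹)
    substrate + target → side product (k5 = 0.11 M⁻¹ s⁻¹)

substrate 15 mM; gas phase 5.3 mM (held); time 8.0 min

- percentages count the substrate that a species holds: one self-condensation product or side product counts as two
- a step written with two of one species runs at k times the square of its concentration and takes two of it each time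
- at the start none of the gas is dissolved
- run time (flask): 8.0 min

- target at 8.0 min, in percent of the substrate charged
- the change that raises the amount of target at 8.0 min, in percent of the substrate charged most ("none" if none brings more than 2 percentage points) (north-east / south / none)
- amount of target at 8.0 min, in percent of the substrate charged, after south

My colleague holds the plateau view: the dissolved gas stands from the start at the level where transfer balances decomposition, 2.75 mM, and the substrate meets that level throughout, which gives 14.3% of target.

I hold the lag view, since the gas starts from nothing. Self-condensation alone gives the substrate a mean over the run of 3.86 mM, and with that mean the capture step is pseudo-first-order in gas, so c(dissolved gas) rises towards 2.45 mM with a rise time of 68.9 s. The substrate's first half-life by self-condensation alone, 53.8 s, is shorter than that rise time, so I replace the rise by a step at the end of the lag and count the exposure, the time integral of c(substrate) from the end of the lag to the reading, 1.19 M·s.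

Capture constant times gas times exposure gives 8.12% of target made, before any loss to the side product. Taking the charge instead of the mean in the rise time would make that 8.94%. Doubling the saturation doubles the gas at the same lag, 16.2%, while doubling the transfer gives 12.6%, which is less.

The forecast, finding that “self-condensation dominates”, stands on the lag side but lower than I do: 7.4%, then south at 13.6%.

The simulation gives 7.39%, and south at 13.5%, a gain of 6.1 percentage points against 3.2 points for north-east. Target made, with the side product's share added back, is 7.90%. The plateau level of 2.75 mM holds for the later run of this flask and not for its start: dissolved gas stands at 1.17 mM at 0.800 min, 2.41 mM at 4.00 min and 2.63 mM at 8.00 min.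

This flask is not at rest. Its 7.5% of substrate, reckoned as also taken by capture at the gas level of the reading, adds 0.657 M·s to the exposure of 1.19 M·s, worth 4.8 points more target made over the whole of that remainder. The flask left until 30.0 min, with 0.71% of its substrate still there, shows 3.9 points more target made. At ten times the time, target stands at 11.2% and substrate at 0.0117%, while decomposed reagent has climbed from 6.36 mM to 79.7 mM.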